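**Strategy.** The butenolide is disconnected at its quaternary carbon C5, at the C5–carboxyl bond and at the O1–C2 lactone bond (ring numbered O1, C2 carbonyl, C3 methoxy, C4 aryl, C5). C5 carries the ring oxygen O1 and a carboxyl carbon, the hallmark of isocyanide addition to a ketone carbonyl, and the C2 carboxyl lies cis to C5 across the C3=C4 double bond, placed to serve as the acid component. An intramolecular Passerini reaction under a chiral phosphoric acid should therefore form the C5–C(O)N bond, close the furanone ring and set the only stereocentre in one operation. Its precursor is an (E)-2-methoxy-3-aryl-4-oxo-5-arylpent-2-enoic acid with both phenols silylated, made by hydroxide opening of a 5-benzylidene butenolide.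

Key step: step 10

Assumption 1: 2-bromo-6-isocyanopyridine is taken as purchasable; otherwise it is two routine steps (formylation, dehydration) from 2-amino-6-bromopyridine.
Assumption 2: the sense of induction of the phosphoric acid cannot be predicted for this new substrate class; the enantiomer of TRIP that favours the R-lactone is used.
Assumption 3: the keto acid precursor is drawn open-chain although it should rest mainly as its racemic lactol ring tautomer (5-benzyl-5-hydroxybutenolide); both forms count as one compound, and salts that are only protonated on work-up are not numbered.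

Step 1
Reactants: 1 methyl glycolate; 2 methoxyacetyl chloride
Product: 3 methyl 2-[(methoxyacetyl)oxy]acetate
Conditions: pyridine, CH2Cl2, 0 °C → rt
Reagents that add atoms: none
Why: Acylation of a primary alcohol with an acid chloride and pyridine is a routine esterification, and neither partner carries a second reactive site.

Step 2
Reactants: 3 methyl 2-[(methoxyacetyl)oxy]acetate
Product: 4 4-hydroxy-3-methoxyfuran-2(5H)-one (3-methoxytetronic acid)
Conditions: KOtBu (2.2 equiv), THF, 0 °C → rt; then 1 M HCl
Reagents that add atoms: none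
Why: Dieckmann condensation as used for tetronic acids from α-acyloxy esters: under reversible deprotonation only the methoxyacetyl enolate can close productively (5-exo-trig onto the methyl ester), and irreversible deprotonation of the acidic tetronic acid pulls the equilibrium to the ring.

Step 3
Reactants: 4 4-hydroxy-3-methoxyfuran-2(5H)-one
Product: 5 4-methoxy-5-oxo-2,5-dihydrofuran-3-yl trifluoromethanesulfonate
Conditions: Tf2O, iPr2NEt, CH2Cl2, −78 → 0 °C
Reagents that add atoms: trifluoromethanesulfonic anhydride, O=S(=O)(OS(=O)(=O)C(F)(F)F)C(F)(F)F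
Why: O-Sulfonylation of the enol of a vinylogous acid with triflic anhydride and a hindered amine should give the enol triflate cleanly at low temperature, the usual activation of tetronic acids for cross-coupling.

Step 4
Reactants: 5 4-methoxy-5-oxo-2,5-dihydrofuran-3-yl trifluoromethanesulfonate; 6 4-hydroxyphenylboronic acid
Product: 7 4-(4-hydroxyphenyl)-3-methoxyfuran-2(5H)-one
Conditions: Pd(PPh3)4 (5 mol%), 2 M aq Na2CO3, THF, 60 °C
Reagents that add atoms: none
Why: Suzuki–Miyaura coupling: the β-triflyloxy enoate is an electron-poor vinyl triflate that undergoes fast oxidative addition, and boronic acids with a free phenol couple under aqueous carbonate, a known entry to 4-aryl-2(5H)-furanones.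

Step 5
Reactants: 7 4-(4-hydroxyphenyl)-3-methoxyfuran-2(5H)-one
Product: 8 3-methoxy-4-[4-(triisopropylsilyloxy)phenyl]furan-2(5H)-one
Conditions: TIPSCl, imidazole, DMF, rt
Reagents that add atoms: triisopropylsilyl chloride, CC(C)[Si](Cl)(C(C)C)C(C)C
Why: Silylation of a phenol with a silyl chloride and imidazole is standard, and the bulky triisopropylsilyl ether is chosen because it must later survive brief hydroxide and methoxide treatment yet fall to fluoride.

Step 6
Reactants: 9 4-hydroxybenzaldehyde; 10 prenyl bromide (1-bromo-3-methylbut-2-ene)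
Product: 11 4-hydroxy-3-(3-methylbut-2-en-1-yl)benzaldehyde
Conditions: KOH (1.1 equiv), H2O, rt
Reagents that add atoms: none
Why: ortho-C-Alkylation of a phenoxide in water, where hydrogen bonding to the phenoxide oxygen shifts the allylic bromide towards carbon and the formyl group blocks the para position; the O-prenyl ether and dialkylated material expected alongside are removed by chromatography.

Step 7
Reactants: 11 4-hydroxy-3-(3-methylbut-2-en-1-yl)benzaldehyde
Product: 12 3-(3-methylbut-2-en-1-yl)-4-(triisopropylsilyloxy)benzaldehyde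
Conditions: TIPSCl, imidazole, DMF, rt
Reagents that add atoms: triisopropylsilyl chloride, CC(C)[Si](Cl)(C(C)C)C(C)C
Why: Phenol silylation as in step 5; the aldehyde and the trisubstituted alkene are inert to these conditions.

Step 8
Reactants: 8 3-methoxy-4-[4-(triisopropylsilyloxy)phenyl]furan-2(5H)-one; 12 3-(3-methylbut-2-en-1-yl)-4-(triisopropylsilyloxy)benzaldehyde
Product: 15 (Z)-3-methoxy-5-[3-(3-methylbut-2-en-1-yl)-4-(triisopropylsilyloxy)benzylidene]-4-[4-(triisopropylsilyloxy)phenyl]furan-2(5H)-one, via 2-silyloxyfuran 13 (not isolated), via aldol silyl ether 14 (not isolated)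
Conditions: TBSOTf (2 equiv), iPr2NEt (3 equiv), CH2Cl2, 0 °C → rt; then DBU (3 equiv), rt
Reagents that add atoms: none
Why: Vinylogous Mukaiyama aldol condensation in one pot: silyl triflate and amine convert 8 into 2-silyloxyfuran 13, which can add to the silyl-activated aldehyde only through C5 because C3 is fully substituted, and DBU then expels silanolate from aldol silyl ether 14 (E1cB) to give the conjugated ylidene, for which the Z isomer is expected as the less crowded one.

Step 9
Reactants: 15 (Z)-5-benzylidene butenolide bis(triisopropylsilyl) ether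
Product: 16 (E)-2-methoxy-5-[3-(3-methylbut-2-en-1-yl)-4-(triisopropylsilyloxy)phenyl]-4-oxo-3-[4-(triisopropylsilyloxy)phenyl]pent-2-enoic acid
Conditions: LiOH·H2O (1.5 equiv), THF/H2O 4:1, 0 °C; then cold 1 M HCl to pH 3
Reagents that add atoms: lithium hydroxide, [Li+].[OH-]
Why: Hydrolysis of an enol lactone: hydroxide adds to the C2 carbonyl and expels the ketone enolate, a far better leaving group than an alkoxide, so ring opening at 0 °C should outrun attack on the hindered aryl silyl ethers, and protonation at the benzylic carbon leaves the benzyl ketone cis to the acid across the tetrasubstituted alkene.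

Step 10
Reactants: 16 (E)-keto acid; 17 2-bromo-6-isocyanopyridine
Product: 19 (R)-N-(6-bromopyridin-2-yl)-4-methoxy-2-[3-(3-methylbut-2-en-1-yl)-4-(triisopropylsilyloxy)benzyl]-5-oxo-3-[4-(triisopropylsilyloxy)phenyl]-2,5-dihydrofuran-2-carboxamide, via cyclic imidate 18 (not isolated)
Conditions: the appropriate enantiomer of TRIP (10 mol%), dry CH2Cl2 (0.2 M), 0 °C → rt
Reagents that add atoms: none
Why: Proposed new method: The phosphoric acid should open the lactol tautomer of 16 and hydrogen-bond both its ketone oxygen and its carboxylic acid, so that the isocyanide carbon of 17 adds to the C5 ketone and the cis carboxylate traps the resulting nitrilium ion (6-exo-dig) as cyclic imidate 18. The C5 oxygen then attacks the C2 carbonyl across the ring (5-exo-trig addition–elimination, a Mumm-type O-to-O acyl shift), which closes the butenolide ring at O1–C2 and releases the secondary amide. The closest known reactions are the racemic Passerini reaction of γ-keto acids to lactone carboxamides and the chiral phosphoric acid-catalysed three-component Passerini reaction of aldehydes; enantioselective addition to a ketone is not known. The C5 stereocentre is set in the C–C bond-forming addition, in which the 3,3'-aryl groups of the catalyst bound to both acid and ketone should shield one face of the carbonyl. The step needs this facial selectivity and needs isocyanide addition to outrun loss of water to ylidene lactone 15: the E tetrasubstituted alkene keeps acid and ketone cis so that trapping is intramolecular, the resting lactol has no free acid so that the uncatalysed pathway is starved, C5 bears no hydrogen so that imidate 18 can only rearrange by acyl shift, and dry aprotic solvent without a dehydrating agent disfavours elimination.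

Step 11
Reactants: 19 (R)-N-(6-bromopyridin-2-yl) butenolide carboxamide bis(triisopropylsilyl) ether
Product: 20 methyl (R)-4-methoxy-2-[3-(3-methylbut-2-en-1-yl)-4-(triisopropylsilyloxy)benzyl]-5-oxo-3-[4-(triisopropylsilyloxy)phenyl]-2,5-dihydrofuran-2-carboxylate
Conditions: NaOMe (1.5 equiv), MeOH/THF 1:1, 0 °C; AcOH quench
Reagents that add atoms: methanol, CO; sodium methoxide, C[O-].[Na+]
Why: Alcoholysis of the amide of a convertible isocyanide: the electron-poor 6-bromopyridin-2-amine is a good leaving group and the α-acyloxy substituent activates the carbonyl, so methoxide should exchange the amide for the methyl ester at 0 °C, while lactone opening is reversible, quaternary C5 cannot epimerise and any silyl ether lost here would be removed in step 12 anyway.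

Step 12
Reactants: 20 methyl ester bis(triisopropylsilyl) ether
Product: 21 methyl (R)-2-[4-hydroxy-3-(3-methylbut-2-en-1-yl)benzyl]-3-(4-hydroxyphenyl)-4-methoxy-5-oxo-2,5-dihydrofuran-2-carboxylate
Conditions: TBAF (2.5 equiv), AcOH (2.5 equiv), THF, 0 °C
Reagents that add atoms: none
Why: Fluoride cleavage of aryl silyl ethers: acetic acid-buffered TBAF removes both silyl groups without the acid that would cyclise the o-prenylphenol to a chromane and without base strong enough to open the lactone or the ester, and C5 is untouched.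

**Compound list**

1 | methyl glycolate | COC(=O)CO | starting material
2 | methoxyacetyl chloride | COCC(=O)Cl | starting material
3 | methyl 2-[(methoxyacetyl)oxy]acetate | COCC(=O)OCC(=O)OC | intermediate
4 | 4-hydroxy-3-methoxyfuran-2(5H)-one | COC1=C(O)COC1=O | intermediate
5 | 4-methoxy-5-oxo-2,5-dihydrofuran-3-yl trifluoromethanesulfonate | COC1=C(OS(=O)(=O)C(F)(F)F)COC1=O | intermediate
6 | 4-hydroxyphenylboronic acid | OB(O)c1ccc(O)cc1 | starting material
7 | 4-(4-hydroxyphenyl)-3-methoxyfuran-2(5H)-one | COC1=C(c2ccc(O)cc2)COC1=O | intermediate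
8 | 3-methoxy-4-[4-(triisopropylsilyloxy)phenyl]furan-2(5H)-one | COC1=C(c2ccc(O[Si](C(C)C)(C(C)C)C(C)C)cc2)COC1=O | intermediate
9 | 4-hydroxybenzaldehyde | O=Cc1ccc(O)cc1 | starting material
10 | prenyl bromide (1-bromo-3-methylbut-2-ene) | CC(C)=CCBr | starting material
11 | 4-hydroxy-3-(3-methylbut-2-en-1-yl)benzaldehyde | CC(C)=CCc1cc(C=O)ccc1O | intermediate
12 | 3-(3-methylbut-2-en-1-yl)-4-(triisopropylsilyloxy)benzaldehyde | CC(C)=CCc1cc(C=O)ccc1O[Si](C(C)C)(C(C)C)C(C)C | intermediate
13 | tert-butyl({3-methoxy-4-[4-(triisopropylsilyloxy)phenyl]furan-2-yl}oxy)dimethylsilane (2-silyloxyfuran, not isolated) | COc1c(-c2ccc(O[Si](C(C)C)(C(C)C)C(C)C)cc2)coc1O[Si](C)(C)C(C)(C)C | intermediate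
14 | 5-{(tert-butyldimethylsilyloxy)[3-(3-methylbut-2-en-1-yl)-4-(triisopropylsilyloxy)phenyl]methyl}-3-methoxy-4-[4-(triisopropylsilyloxy)phenyl]furan-2(5H)-one (aldol silyl ether, diastereomer mixture, not isolated) | COC1=C(c2ccc(O[Si](C(C)C)(C(C)C)C(C)C)cc2)C(C(O[Si](C)(C)C(C)(C)C)c2ccc(O[Si](C(C)C)(C(C)C)C(C)C)c(CC=C(C)C)c2)OC1=O | intermediate
15 | (Z)-3-methoxy-5-[3-(3-methylbut-2-en-1-yl)-4-(triisopropylsilyloxy)benzylidene]-4-[4-(triisopropylsilyloxy)phenyl]furan-2(5H)-one | COC1=C(c2ccc(O[Si](C(C)C)(C(C)C)C(C)C)cc2)/C(=C/c2ccc(O[Si](C(C)C)(C(C)C)C(C)C)c(CC=C(C)C)c2)OC1=O | intermediate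
16 | (E)-2-methoxy-5-[3-(3-methylbut-2-en-1-yl)-4-(triisopropylsilyloxy)phenyl]-4-oxo-3-[4-(triisopropylsilyloxy)phenyl]pent-2-enoic acid (carboxyl cis to the ketone; open form of the racemic lactol) | OC(=O)/C(OC)=C(/c1ccc(O[Si](C(C)C)(C(C)C)C(C)C)cc1)C(=O)Cc1ccc(O[Si](C(C)C)(C(C)C)C(C)C)c(CC=C(C)C)c1 | intermediate
17 | 2-bromo-6-isocyanopyridine | [C-]#[N+]c1cccc(Br)n1 | starting material
18 | (R)-6-[(6-bromopyridin-2-yl)imino]-5-hydroxy-3-methoxy-5-[3-(3-methylbut-2-en-1-yl)-4-(triisopropylsilyloxy)benzyl]-4-[4-(triisopropylsilyloxy)phenyl]-5,6-dihydro-2H-pyran-2-one (cyclic imidate, not isolated) | COC1=C(c2ccc(O[Si](C(C)C)(C(C)C)C(C)C)cc2)[C@](O)(Cc2ccc(O[Si](C(C)C)(C(C)C)C(C)C)c(CC=C(C)C)c2)C(=Nc2cccc(Br)n2)OC1=O | intermediate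
19 | (R)-N-(6-bromopyridin-2-yl)-4-methoxy-2-[3-(3-methylbut-2-en-1-yl)-4-(triisopropylsilyloxy)benzyl]-5-oxo-3-[4-(triisopropylsilyloxy)phenyl]-2,5-dihydrofuran-2-carboxamide | O=C(Nc1cccc(Br)n1)[C@]1(Cc2ccc(O[Si](C(C)C)(C(C)C)C(C)C)c(CC=C(C)C)c2)OC(=O)C(OC)=C1c1ccc(O[Si](C(C)C)(C(C)C)C(C)C)cc1 | intermediate
20 | methyl (R)-4-methoxy-2-[3-(3-methylbut-2-en-1-yl)-4-(triisopropylsilyloxy)benzyl]-5-oxo-3-[4-(triisopropylsilyloxy)phenyl]-2,5-dihydrofuran-2-carboxylate | COC(=O)[C@]1(Cc2ccc(O[Si](C(C)C)(C(C)C)C(C)C)c(CC=C(C)C)c2)OC(=O)C(OC)=C1c1ccc(O[Si](C(C)C)(C(C)C)C(C)C)cc1 | intermediate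
21 | methyl (R)-2-[4-hydroxy-3-(3-methylbut-2-en-1-yl)benzyl]-3-(4-hydroxyphenyl)-4-methoxy-5-oxo-2,5-dihydrofuran-2-carboxylate | COC(=O)[C@]1(Cc2ccc(O)c(CC=C(C)C)c2)OC(=O)C(OC)=C1c1ccc(O)cc1 | target

**Totals**

Total step count: 12. Longest linear sequence: 10 steps (steps 1–5 and 8–12); steps 6–7 form the two-step aldehyde branch.

**Steps most likely to fail**

1. Step 10. The catalysed pathway may not outrun addition promoted by the substrate's own acid, which would erode facial selectivity. The hindered ketone, which is also a vinylogous ester, may add the isocyanide only slowly. Fallback on known chemistry: 16 and 17 are combined without catalyst in concentrated toluene at rt to 40 °C, the classical Passerini reaction of a keto acid, which should give the racemic N-(6-bromopyridin-2-yl) amide F1. Preparative chromatography on a chiral stationary phase then separates 19 from its mirror image, the (S)-amide F2, and the route is rejoined at 19.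

2. Step 11. Methoxide attack on the amide next to the quaternary centre may be slow, so that cleavage of the silyl ethers, lactone opening or substitution of the pyridyl bromide compete. Fallback: 19 is treated with Boc2O and catalytic DMAP in MeCN to give the N-Boc imide F3. Its doubly activated acyl group should be cleaved by catalytic K2CO3 in MeOH at 0 °C, which returns to the route at 20 with tert-butyl (6-bromopyridin-2-yl)carbamate as the leaving group.

3. Step 9. Hydroxide may strip one or both aryl silyl ethers while it opens the lactone, leaving a mixture of silylation states. Fallback: 15 is treated with excess aqueous NaOH in THF/MeOH so that ring opening and desilylation both go to completion, giving after acidification the dihydroxy keto acid F4. TIPSCl and imidazole in DMF then silylate both phenols and the acid to the bis(silyl ether) silyl ester F5. Brief K2CO3 in aqueous MeOH/THF at 0 °C, followed by acidification, should hydrolyse only the labile silyl ester and return to the route at 16.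

**Further compounds**

F1 | step 10 | racemic N-(6-bromopyridin-2-yl)-4-methoxy-2-[3-(3-methylbut-2-en-1-yl)-4-(triisopropylsilyloxy)benzyl]-5-oxo-3-[4-(triisopropylsilyloxy)phenyl]-2,5-dihydrofuran-2-carboxamide | O=C(Nc1cccc(Br)n1)C1(Cc2ccc(O[Si](C(C)C)(C(C)C)C(C)C)c(CC=C(C)C)c2)OC(=O)C(OC)=C1c1ccc(O[Si](C(C)C)(C(C)C)C(C)C)cc1
F2 | step 10 | (S)-enantiomer of amide 19 | O=C(Nc1cccc(Br)n1)[C@@]1(Cc2ccc(O[Si](C(C)C)(C(C)C)C(C)C)c(CC=C(C)C)c2)OC(=O)C(OC)=C1c1ccc(O[Si](C(C)C)(C(C)C)C(C)C)cc1
F3 | step 11 | tert-butyl (R)-(6-bromopyridin-2-yl){4-methoxy-2-[3-(3-methylbut-2-en-1-yl)-4-(triisopropylsilyloxy)benzyl]-5-oxo-3-[4-(triisopropylsilyloxy)phenyl]-2,5-dihydrofuran-2-carbonyl}carbamate | CC(C)(C)OC(=O)N(c1cccc(Br)n1)C(=O)[C@]1(Cc2ccc(O[Si](C(C)C)(C(C)C)C(C)C)c(CC=C(C)C)c2)OC(=O)C(OC)=C1c1ccc(O[Si](C(C)C)(C(C)C)C(C)C)cc1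
F4 | step 9 | (E)-5-[4-hydroxy-3-(3-methylbut-2-en-1-yl)phenyl]-3-(4-hydroxyphenyl)-2-methoxy-4-oxopent-2-enoic acid | OC(=O)/C(OC)=C(/c1ccc(O)cc1)C(=O)Cc1ccc(O)c(CC=C(C)C)c1
F5 | step 9 | triisopropylsilyl (E)-2-methoxy-5-[3-(3-methylbut-2-en-1-yl)-4-(triisopropylsilyloxy)phenyl]-4-oxo-3-[4-(triisopropylsilyloxy)phenyl]pent-2-enoate | CC(C)[Si](OC(=O)/C(OC)=C(/c1ccc(O[Si](C(C)C)(C(C)C)C(C)C)cc1)C(=O)Cc1ccc(O[Si](C(C)C)(C(C)C)C(C)C)c(CC=C(C)C)c1)(C(C)C)C(C)C
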